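The synthesis rests on building benzo ring A of the chromone de novo across C5–C6 and C4a–C8a. The key step exploits the 1,2,4-trioxygenation of ring A (O1 on C8a, methoxy groups on C7 and C6) with the acyl carbon C4 on C4a, which is the pattern a 1,3,4-trimethoxy-1-silyloxybutadiene imprints on an ynone. One operation, [4+2] cycloaddition to the terminal alkyne of a cross-conjugated diynone followed by loss of methanol and silyl, gives the 2-hydroxyaryl ynone with all ring A oxygens placed. Its remaining ynone then closes the pyranone. The precursor pair is the silyl ketene acetal diene and 7-(4-benzyloxy-3-methoxyphenyl)hepta-1,4-diyn-3-one.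

Key step: step 6

Remark: the target has no stereocentre, and the silyloxy diene is used as its mixture of double-bond isomers because both sp3 carbons of the cycloadduct are flattened on aromatization. The trimethylsilyl group is kept so that the aryl silyl ether falls off in the same work-up. The side-chain phenol is carried as its benzyl ether because a free phenol would protonate the ketene acetal and would not survive the lithium amide chemistry. The acetylide that the ketone-to-alkyne conversion leaves in the flask is acylated directly, so the terminal alkyne is not isolated on the main route.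

**Route**

Step 1
Reactants: 1 methyl 4-methoxyacetoacetate
Product: 3 methyl (E)-3,4-dimethoxybut-2-enoate, via dimethyl ketal 2 (not isolated)
Conditions: HC(OMe)3, H2SO4 (cat.), MeOH, rt; then distillation at reduced pressure
Reagents that add atoms: trimethyl orthoformate, COC(OC)OC
Why: Acid-catalysed exchange with the orthoester converts the ketone into its dimethyl ketal and thermal loss of methanol during distillation gives the conjugated β-methoxy enoate (enol ether formation from a β-keto ester), expected as the (E)-isomer with the methoxy group anti to the ester.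

Step 2
Reactants: 3 methyl (E)-3,4-dimethoxybut-2-enoate
Product: 5 1,3,4-trimethoxy-1-(trimethylsilyloxy)buta-1,3-diene (mixture of double-bond isomers), via lithium dienolate 4 (not isolated)
Conditions: LiN(i-Pr)2, THF, −78 °C; Me3SiCl, −78 °C → rt; pentane, filtration, used crude
Reagents that add atoms: chlorotrimethylsilane, C[Si](C)(C)Cl
Why: The lithium amide removes a γ-proton from the CH2OMe group syn to the ester carbonyl to give the extended ester enolate, which chlorotrimethylsilane traps on oxygen, the standard formation of a vinylogous silyl ketene acetal from a β-alkoxy enoate.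

Step 3
Reactants: 6 zingerone
Product: 7 4-(4-benzyloxy-3-methoxyphenyl)butan-2-one
Conditions: BnBr, K2CO3, DMF, rt
Reagents that add atoms: benzyl bromide, BrCc1ccccc1
Why: Williamson ether synthesis on the phenoxide, which carbonate generates selectively because the phenol is far more acidic than the ketone α-hydrogens.

Step 4
Reactants: 7 4-(4-benzyloxy-3-methoxyphenyl)butan-2-one
Product: 12 5-(4-benzyloxy-3-methoxyphenyl)-N-methoxy-N-methylpent-2-ynamide, via lithium enolate 8 (not isolated), via enol phosphate 9 (not isolated), via terminal alkyne 10 (not isolated), via lithium acetylide 11 (not isolated)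
Conditions: LiN(i-Pr)2 (1.05 equiv), THF, −78 °C; ClP(O)(OEt)2 (1.05 equiv), −78 °C → rt; LiN(i-Pr)2 (2.05 equiv), −78 °C → rt; ClC(O)N(OMe)Me (1.5 equiv), −78 → 0 °C; aq. NH4Cl
Reagents that add atoms: N-methoxy-N-methylcarbamoyl chloride, CON(C)C(Cl)=O
Why: Kinetic deprotonation at the methyl group, O-phosphorylation of the terminal enolate and base-induced β-elimination of diethyl phosphate give the alkyne, which the remaining amide base converts into the acetylide (methyl ketone to alkyne conversion by enol phosphate elimination), and this is acylated in the same flask by the carbamoyl chloride in a nucleophilic acyl substitution that hindered diisopropylamine should not intercept at −78 °C and that stops at the Weinreb ynamide because this is a poor electrophile for a second acetylide at low temperature.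

Step 5
Reactants: 12 5-(4-benzyloxy-3-methoxyphenyl)-N-methoxy-N-methylpent-2-ynamide; 13 ethynylmagnesium bromide
Product: 15 7-(4-benzyloxy-3-methoxyphenyl)hepta-1,4-diyn-3-one, via magnesium hemiaminal 14 (not isolated)
Conditions: THF, 0 °C; inverse quench into cold 1 M HCl; used promptly
Reagents that add atoms: none
Why: Weinreb ketone synthesis, in which the alkynyl Grignard reagent adds once to the amide carbonyl to give a chelated tetrahedral magnesium alkoxide that survives until the inverse acidic quench, which also protonates the released N,O-dimethylhydroxylamine so that it cannot add to the diynone.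

Step 6
Reactants: 15 7-(4-benzyloxy-3-methoxyphenyl)hepta-1,4-diyn-3-one; 5 1,3,4-trimethoxy-1-(trimethylsilyloxy)buta-1,3-diene
Product: 18 5-(4-benzyloxy-3-methoxyphenyl)-1-(2-hydroxy-4,5-dimethoxyphenyl)pent-2-yn-1-one, via cycloadduct 16 (not isolated), via aryl silyl ether 17 (not isolated)
Conditions: 5 (1.5 equiv), toluene, −20 °C → rt; then 1 M HCl, THF, 0 °C
Reagents that add atoms: none
Why: Proposed new method: the polarized diene 5, whose C4 carries the largest HOMO coefficient because the ketene acetal oxygens on C1 and the methoxy group on C3 all push electron density there, should bond through C4 to the unsubstituted β-carbon of the terminal ynone of 15 and through C1 to its α-carbon, either in a concerted asynchronous [4+2] cycloaddition or stepwise by Mukaiyama–Michael addition and ring closure of the allenolate onto the silyloxycarbenium ion, both giving cyclohexa-1,4-diene 16 with the new bonds C5–C6 and C4a–C8a. The closest known reaction type is the Diels–Alder addition and aromatization of 1-alkoxy-1-silyloxy-1,3-dienes with acetylenic ketones, esters and quinones, whereas this tetra-oxygenated diene and a cross-conjugated diynone partner are untested. Ring A is closed as a six-membered carbocycle by intermolecular [4+2] annulation, and because 16 carries a mixed ketal at C8a and a hydrogen at C6, 1,4-elimination of methanol gives arene 17 and aqueous acid cleaves its labile silyl ether to the hydrogen-bonded phenol 18. No stereocentre remains, since the sp3 carbons C6 and C8a of 16 are flattened on aromatization and the isomer mixture of 5 therefore converges. The step needs regioselectivity (C4 to the β-carbon) and site selectivity for the terminal over the internal alkyne: the first follows from the matched polarization of both partners, the second from the open β-carbon of the terminal ynone against the CH2CH2Ar-bearing β-carbon of the other arm and from the lower electrophilicity of the ortho-oxygenated aryl ynone once formed. Hydrolytic work-up also secures the phenol over the methyl ether, because collapse of the C8a ketal to the dienone leaves only tautomerization to 18.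

Step 7
Reactants: 18 5-(4-benzyloxy-3-methoxyphenyl)-1-(2-hydroxy-4,5-dimethoxyphenyl)pent-2-yn-1-one
Product: 20 2-[2-(4-benzyloxy-3-methoxyphenyl)ethyl]-6,7-dimethoxy-4H-chromen-4-one, via enaminone 19 (not isolated)
Conditions: Et2NH, EtOH, rt → 50 °C
Reagents that add atoms: none
Why: Conjugate addition of diethylamine to the ynone gives a β-amino enone whose β-carbon is attacked by the ortho phenol in a 6-endo ring closure with expulsion of the amine, the amine-mediated cyclization of 2-hydroxyaryl ynones to chromones that avoids the 5-exo benzofuranone pathway.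

Step 8
Reactants: 20 2-[2-(4-benzyloxy-3-methoxyphenyl)ethyl]-6,7-dimethoxy-4H-chromen-4-one
Product: 21 2-[2-(4-hydroxy-3-methoxyphenyl)ethyl]-6,7-dimethoxy-4H-chromen-4-one
Conditions: H2 (1 atm), 10% Pd/C, EtOAc, rt
Reagents that add atoms: none
Why: Palladium-catalysed hydrogenolysis cleaves the benzylic C–O bond of the aryl benzyl ether much faster than it saturates the electron-rich vinylogous ester C2=C3 bond of the chromone, so the reaction is stopped once the benzyl ether is consumed.

**Compound list**

1 | methyl 4-methoxyacetoacetate (methyl 4-methoxy-3-oxobutanoate) | COCC(=O)CC(=O)OC | starting material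
2 | methyl 3,3,4-trimethoxybutanoate (dimethyl ketal, not isolated) | COCC(OC)(OC)CC(=O)OC | intermediate
3 | methyl (E)-3,4-dimethoxybut-2-enoate | COC/C(OC)=C\C(=O)OC | intermediate
4 | lithium 1,3,4-trimethoxybuta-1,3-dien-1-olate (lithium dienolate, geometry not defined, not isolated) | COC=C(OC)C=C(OC)O[Li] | intermediate
5 | 1,3,4-trimethoxy-1-(trimethylsilyloxy)buta-1,3-diene (mixture of double-bond isomers) | COC=C(OC)C=C(OC)O[Si](C)(C)C | intermediate
6 | zingerone, 4-(4-hydroxy-3-methoxyphenyl)butan-2-one | CC(=O)CCc1ccc(O)c(OC)c1 | starting material
7 | 4-(4-benzyloxy-3-methoxyphenyl)butan-2-one | CC(=O)CCc1ccc(OCc2ccccc2)c(OC)c1 | intermediate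
8 | lithium 4-(4-benzyloxy-3-methoxyphenyl)but-1-en-2-olate (kinetic enolate, not isolated) | C=C(O[Li])CCc1ccc(OCc2ccccc2)c(OC)c1 | intermediate
9 | diethyl 4-(4-benzyloxy-3-methoxyphenyl)but-1-en-2-yl phosphate (not isolated) | C=C(CCc1ccc(OCc2ccccc2)c(OC)c1)OP(=O)(OCC)OCC | intermediate
10 | 4-(4-benzyloxy-3-methoxyphenyl)but-1-yne (terminal alkyne, not isolated) | C#CCCc1ccc(OCc2ccccc2)c(OC)c1 | intermediate
11 | [4-(4-benzyloxy-3-methoxyphenyl)but-1-yn-1-yl]lithium (not isolated) | [Li]C#CCCc1ccc(OCc2ccccc2)c(OC)c1 | intermediate
12 | 5-(4-benzyloxy-3-methoxyphenyl)-N-methoxy-N-methylpent-2-ynamide | CON(C)C(=O)C#CCCc1ccc(OCc2ccccc2)c(OC)c1 | intermediate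
13 | ethynylmagnesium bromide | C#C[Mg]Br | starting material
14 | bromomagnesium 7-(4-benzyloxy-3-methoxyphenyl)-3-[methoxy(methyl)amino]hepta-1,4-diyn-3-olate (not isolated) | C#CC(O[Mg]Br)(N(C)OC)C#CCCc1ccc(OCc2ccccc2)c(OC)c1 | intermediate
15 | 7-(4-benzyloxy-3-methoxyphenyl)hepta-1,4-diyn-3-one | C#CC(=O)C#CCCc1ccc(OCc2ccccc2)c(OC)c1 | intermediate
16 | 5-(4-benzyloxy-3-methoxyphenyl)-1-[3,4,6-trimethoxy-6-(trimethylsilyloxy)cyclohexa-1,4-dien-1-yl]pent-2-yn-1-one (mixture of diastereomers, not isolated) | COC1C=C(C(=O)C#CCCc2ccc(OCc3ccccc3)c(OC)c2)C(OC)(O[Si](C)(C)C)C=C1OC | intermediate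
17 | 5-(4-benzyloxy-3-methoxyphenyl)-1-[4,5-dimethoxy-2-(trimethylsilyloxy)phenyl]pent-2-yn-1-one (not isolated) | COc1cc(O[Si](C)(C)C)c(C(=O)C#CCCc2ccc(OCc3ccccc3)c(OC)c2)cc1OC | intermediate
18 | 5-(4-benzyloxy-3-methoxyphenyl)-1-(2-hydroxy-4,5-dimethoxyphenyl)pent-2-yn-1-one | COc1cc(O)c(C(=O)C#CCCc2ccc(OCc3ccccc3)c(OC)c2)cc1OC | intermediate
19 | 5-(4-benzyloxy-3-methoxyphenyl)-3-(diethylamino)-1-(2-hydroxy-4,5-dimethoxyphenyl)pent-2-en-1-one (geometry not defined, not isolated) | CCN(CC)C(CCc1ccc(OCc2ccccc2)c(OC)c1)=CC(=O)c1cc(OC)c(OC)cc1O | intermediate
20 | 2-[2-(4-benzyloxy-3-methoxyphenyl)ethyl]-6,7-dimethoxy-4H-chromen-4-one | COc1cc(CCc2cc(=O)c3cc(OC)c(OC)cc3o2)ccc1OCc1ccccc1 | intermediate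
21 | 2-[2-(4-hydroxy-3-methoxyphenyl)ethyl]-6,7-dimethoxy-4H-chromen-4-one | COc1cc(CCc2cc(=O)c3cc(OC)c(OC)cc3o2)ccc1O | target

**Step count**

Total: 8 steps (2 to the diene, 3 to the diynone, the key step, 2 to finish). Longest linear sequence: 6 steps (steps 3 to 8, from zingerone).

**Steps most likely to fail**

Step 6 (proposed new method). The diene may bond at the internal alkyne or through the wrong terminus, the diynone may oligomerize by repeated Michael addition, or the adduct may aromatize by loss of silanol instead of methanol. The fallback uses known chemistry, sets out from ketone 7 and returns at chromone 20. Step 4 is run as far as acetylide 11 and quenched with water in place of the carbamoyl chloride, so that 4-(4-benzyloxy-3-methoxyphenyl)but-1-yne 10 is isolated. Commercial 3,4-dimethoxyphenol is iodinated para to its 3-methoxy group (N-iodosuccinimide, MeCN, 0 °C) to give 2-iodo-4,5-dimethoxyphenol F1. F1, alkyne 10 and CO are then joined by carbonylative Sonogashira coupling in diethylamine (PdCl2(PPh3)2, CO, Et2NH, heat). Ynone 18 forms in the flask and is closed by the amine to 20. Ring A then comes from the aromatic pool and steps 1, 2 and 5 fall away.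

Step 5. The released N,O-dimethylhydroxylamine or excess Grignard reagent may add in conjugate fashion to the doubly activated diynone during the quench, or the diynone may decompose on isolation. The fallback sets out from Weinreb amide 12 and returns at diynone 15. Reduction of 12 with i-Bu2AlH (THF, −78 °C, quench into cold 1 M HCl) should give 5-(4-benzyloxy-3-methoxyphenyl)pent-2-ynal F2. Ethynylmagnesium bromide 13 then adds to the aldehyde (THF, 0 °C) to give racemic 7-(4-benzyloxy-3-methoxyphenyl)hepta-1,4-diyn-3-ol F3, which can be stored. Oxidation with MnO2 (CH2Cl2, rt) or Dess–Martin periodinane just before the key step releases 15 with no amine present.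

Step 4. Acylation of the acetylide in the one-flask sequence may stay incomplete because residual lithium amide consumes the carbamoyl chloride, or amide base may add to the ynamide once it has formed. The fallback sets out from ketone 7 (through acetylide 11, formed as in step 4) and returns at Weinreb amide 12. The acetylide solution is poured onto solid CO2, a trap that the amine and the phosphate salt do not disturb, and acidified with HCl to give 5-(4-benzyloxy-3-methoxyphenyl)pent-2-ynoic acid F4, which is purified by base extraction. Amide coupling of F4 with MeNH(OMe)·HCl (N-ethyl-N'-(3-dimethylaminopropyl)carbodiimide hydrochloride, N-methylmorpholine, CH2Cl2, 0 °C) then gives 12.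

**Further compounds**

F1 | step 6 | 2-iodo-4,5-dimethoxyphenol | COc1cc(O)c(I)cc1OC
F2 | step 5 | 5-(4-benzyloxy-3-methoxyphenyl)pent-2-ynal | O=CC#CCCc1ccc(OCc2ccccc2)c(OC)c1
F3 | step 5 | 7-(4-benzyloxy-3-methoxyphenyl)hepta-1,4-diyn-3-ol (racemic) | C#CC(O)C#CCCc1ccc(OCc2ccccc2)c(OC)c1
F4 | step 4 | 5-(4-benzyloxy-3-methoxyphenyl)pent-2-ynoic acid | OC(=O)C#CCCc1ccc(OCc2ccccc2)c(OC)c1
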